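**Retrosynthetic overview**
1. Each Ar–CH2–Ar bridge is cut only on the central-ring side. The bridge carbons are not formaldehyde but the formyl carbons of two fully substituted outer-ring aldehydes, 7 (right ring) and 12 (left ring).
2. Each aldehyde is joined to phlorobutyrophenone 13 by a one-pot borohydride reduction / o-quinone methide C-arylation: 7 + 13 gives dimer 16, then 12 + 16 gives the target 19.
3. 7 and 12 are formyl/butanoyl-transposed isomers, both made from 2,4,6-trimethoxytoluene 1 by the same three operations in opposite order (butanoylation, BCl3, formylation versus formylation, BCl3, butanoylation).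
4. The carbonyl present during the BCl3 step decides which two OMe groups are cleaved, so the surviving OMe ends up para to the butanoyl group in the right ring and para to the bridge carbon in the left ring. Every later substitution goes to the single open ring position.
5. No ring is constructed: all three benzene rings are bought (1 twice, 13 once). Assembly order is right ring + central ring, then left ring.

Assumption: the target has no stereocentre and no stereogenic double bond (it is achiral), so "single enantiomer" needs no stereocontrol and the route is judged on regiocontrol; 1, 2 and 13 are taken as commercially available.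

**Step 1**
Reactants: 1 2,4,6-trimethoxytoluene; 2 butanoyl chloride
Product: 3 1-(2,4,6-trimethoxy-3-methylphenyl)butan-1-one
Conditions: AlCl3 (1.2 equiv), CH2Cl2, 0 °C, 2 h; ice/1 M HCl
Reagents that add atoms: butanoyl chloride CCCC(=O)Cl
Why: Friedel–Crafts acylation; the two open positions of 1 are equivalent and the ketone deactivates the ring, so one mono-ketone forms (any ortho-demethylated by-product converges in step 2).

**Step 2**
Reactants: 3 1-(2,4,6-trimethoxy-3-methylphenyl)butan-1-one
Product: 5 aspidinol [1-(2,6-dihydroxy-4-methoxy-3-methylphenyl)butan-1-one], via bis(dichloroboryl) ether 4 (not isolated)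
Conditions: BCl3 (4 equiv), CH2Cl2, −10 °C → rt, 16 h; then ice-water/1 M HCl, rt
Reagents that add atoms: none
Why: Chelation-directed Lewis-acid ether cleavage: BCl3 held by the ketone oxygen removes only the two methoxy groups ortho to the carbonyl and leaves the para methoxy group.

**Step 3**
Reactants: 5 aspidinol
Product: 7 3-butanoyl-2,4-dihydroxy-6-methoxy-5-methylbenzaldehyde (5-formylaspidinol), via α-chloro methyl ether 6 (not isolated)
Conditions: Cl2CHOMe (1.5 equiv), TiCl4 (3 equiv), CH2Cl2, −10 → 0 °C, 2 h; then 1 M HCl, rt, 1 h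
Reagents that add atoms: dichloromethyl methyl ether COC(Cl)Cl; water O
Why: Rieche formylation at the only unsubstituted ring carbon of aspidinol; chosen over Vilsmeier conditions, which can attack the α-methylene of an o-hydroxyaryl ketone and close a chromone.

**Step 4**
Reactants: 1 2,4,6-trimethoxytoluene
Product: 9 2,4,6-trimethoxy-3-methylbenzaldehyde, via aryl iminium chloride 8 (not isolated)
Conditions: POCl3 (1.2 equiv), DMF, 0 °C → rt, 4 h; then ice-water, rt
Reagents that add atoms: N,N-dimethylformamide CN(C)C=O; water O
Why: Vilsmeier–Haack formylation; the two open positions are equivalent and the iminium substituent deactivates the ring, so a single mono-aldehyde results.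

**Step 5**
Reactants: 9 2,4,6-trimethoxy-3-methylbenzaldehyde
Product: 11 2,6-dihydroxy-4-methoxy-3-methylbenzaldehyde, via bis(dichloroboryl) ether 10 (not isolated)
Conditions: BCl3 (4 equiv), CH2Cl2, −10 °C → rt, 16 h; then ice-water/1 M HCl, rt
Reagents that add atoms: none
Why: The same chelation-directed demethylation, now steered by the formyl group, so the two hydroxyls flank the future bridge carbon and the methoxy group stays para to it; this sets the left-ring substitution pattern.

**Step 6**
Reactants: 11 2,6-dihydroxy-4-methoxy-3-methylbenzaldehyde; 2 butanoyl chloride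
Product: 12 3-butanoyl-2,6-dihydroxy-4-methoxy-5-methylbenzaldehyde
Conditions: butanoyl chloride (1.3 equiv), TiCl4 (3 equiv), CH2Cl2/MeNO2, 0 °C → rt, 6 h; then 1 M HCl
Reagents that add atoms: butanoyl chloride CCCC(=O)Cl
Why: Friedel–Crafts acylation at the one remaining ring position, which is still activated by an ortho OH, a para OH and an ortho OMe; TiCl4 at or below rt should not cleave the methoxy group.

**Step 7**
Reactants: 7 3-butanoyl-2,4-dihydroxy-6-methoxy-5-methylbenzaldehyde; 13 1-(2,4,6-trihydroxyphenyl)butan-1-one (3 equiv)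
Product: 16 1-[3-[(3-butanoyl-2,4-dihydroxy-6-methoxy-5-methylphenyl)methyl]-2,4,6-trihydroxyphenyl]butan-1-one, via hydroxymethyl aspidinol 14 (not isolated), via o-quinone methide 15 (not isolated)
Conditions: 0.2 M aq NaOH/THF (1:1), Ar, 0 °C; NaBH4 (0.4 equiv) added over 1 h; 0 → 15 °C, 2 h; then 1 M HCl to pH 3
Reagents that add atoms: none
Why: Proposed new method: borohydride reduces only the aldehyde (the chelated, phenolate-deactivated aryl ketones are inert at 0 °C) to hydroxymethyl phenolate 14, which loses hydroxide to o-quinone methide 15 as the hydroxymethyl intermediate of the classical alkaline formaldehyde coupling of acylphloroglucinols does, and 15 is captured at carbon (Michael-type Friedel–Crafts alkylation) by the phenolate of 13, present in threefold excess from the start so that C-arylation outruns hydride addition to 15 and double alkylation of 13; the closest known reactions are that alkaline HCHO coupling and hydride-triggered o-quinone methide generation from salicylaldehyde derivatives.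

**Step 8**
Reactants: 12 3-butanoyl-2,6-dihydroxy-4-methoxy-5-methylbenzaldehyde (1.1 equiv); 16 1-[3-[(3-butanoyl-2,4-dihydroxy-6-methoxy-5-methylphenyl)methyl]-2,4,6-trihydroxyphenyl]butan-1-one
Product: 19 1-[3-[(3-butanoyl-2,4-dihydroxy-6-methoxy-5-methylphenyl)methyl]-5-[(3-butanoyl-2,6-dihydroxy-4-methoxy-5-methylphenyl)methyl]-2,4,6-trihydroxyphenyl]butan-1-one (target), via benzylic alcohol 17 (not isolated), via o-quinone methide 18 (not isolated)
Conditions: 0.2 M aq NaOH/THF (1:1), Ar, 0 °C; NaBH4 (0.45 equiv) added over 1 h; 0 → 15 °C, 2 h; then 1 M HCl to pH 3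
Reagents that add atoms: none
Why: Proposed new method: the same one-pot aldehyde reduction, hydroxide loss to o-quinone methide 18 and Michael-type C-alkylation, now with complete site control because 18 has no ring C–H and 16 has exactly one nucleophilic ring carbon, so only the cross-coupled trimer can form and no stereocentre arises; the closest known reaction is the alkaline formaldehyde coupling of acylphloroglucinols, whose hydroxymethyl intermediate is here made regiospecifically from a ring aldehyde.

**Compound list**
1 | 2,4,6-trimethoxytoluene | Cc1c(OC)cc(OC)cc1OC | starting material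
2 | butanoyl chloride | CCCC(=O)Cl | starting material
3 | 1-(2,4,6-trimethoxy-3-methylphenyl)butan-1-one | CCCC(=O)c1c(OC)cc(OC)c(C)c1OC | intermediate
4 | 1-[2,6-bis(dichloroboranyloxy)-4-methoxy-3-methylphenyl]butan-1-one | CCCC(=O)c1c(OB(Cl)Cl)cc(OC)c(C)c1OB(Cl)Cl | intermediate
5 | aspidinol, 1-(2,6-dihydroxy-4-methoxy-3-methylphenyl)butan-1-one | CCCC(=O)c1c(O)cc(OC)c(C)c1O | intermediate
6 | 1-[3-[chloro(methoxy)methyl]-2,6-dihydroxy-4-methoxy-5-methylphenyl]butan-1-one (racemic, transient) | CCCC(=O)c1c(O)c(C(Cl)OC)c(OC)c(C)c1O | intermediate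
7 | 3-butanoyl-2,4-dihydroxy-6-methoxy-5-methylbenzaldehyde | CCCC(=O)c1c(O)c(C=O)c(OC)c(C)c1O | intermediate
8 | N,N-dimethyl-1-(2,4,6-trimethoxy-3-methylphenyl)methaniminium chloride | COc1cc(OC)c(C=[N+](C)C)c(OC)c1C.[Cl-] | intermediate
9 | 2,4,6-trimethoxy-3-methylbenzaldehyde | COc1cc(OC)c(C=O)c(OC)c1C | intermediate
10 | 2,6-bis(dichloroboranyloxy)-4-methoxy-3-methylbenzaldehyde | COc1cc(OB(Cl)Cl)c(C=O)c(OB(Cl)Cl)c1C | intermediate
11 | 2,6-dihydroxy-4-methoxy-3-methylbenzaldehyde | COc1cc(O)c(C=O)c(O)c1C | intermediate
12 | 3-butanoyl-2,6-dihydroxy-4-methoxy-5-methylbenzaldehyde | CCCC(=O)c1c(OC)c(C)c(O)c(C=O)c1O | intermediate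
13 | 1-(2,4,6-trihydroxyphenyl)butan-1-one (phlorobutyrophenone) | CCCC(=O)c1c(O)cc(O)cc1O | starting material
14 | 1-[2,6-dihydroxy-3-(hydroxymethyl)-4-methoxy-5-methylphenyl]butan-1-one | CCCC(=O)c1c(O)c(CO)c(OC)c(C)c1O | intermediate
15 | 2-butanoyl-3-hydroxy-5-methoxy-4-methyl-6-methylidenecyclohexa-2,4-dien-1-one | CCCC(=O)C1=C(O)C(C)=C(OC)C(=C)C1=O | intermediate
16 | 1-[3-[(3-butanoyl-2,4-dihydroxy-6-methoxy-5-methylphenyl)methyl]-2,4,6-trihydroxyphenyl]butan-1-one | CCCC(=O)c1c(O)cc(O)c(Cc2c(O)c(C(=O)CCC)c(O)c(C)c2OC)c1O | intermediate
17 | 1-[2,4-dihydroxy-3-(hydroxymethyl)-6-methoxy-5-methylphenyl]butan-1-one | CCCC(=O)c1c(OC)c(C)c(O)c(CO)c1O | intermediate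
18 | 4-butanoyl-3-hydroxy-5-methoxy-6-methyl-2-methylidenecyclohexa-3,5-dien-1-one | CCCC(=O)C1=C(O)C(=C)C(=O)C(C)=C1OC | intermediate
19 | 1-[3-[(3-butanoyl-2,4-dihydroxy-6-methoxy-5-methylphenyl)methyl]-5-[(3-butanoyl-2,6-dihydroxy-4-methoxy-5-methylphenyl)methyl]-2,4,6-trihydroxyphenyl]butan-1-one (achiral) | CCCC(=O)c1c(O)c(Cc2c(O)c(C)c(OC)c(C(=O)CCC)c2O)c(O)c(Cc2c(O)c(C(=O)CCC)c(O)c(C)c2OC)c1O | target

**Totals**
Total step count: 8.
Longest linear sequence: 5 steps (steps 1, 2, 3, 7, 8); the left-ring branch (steps 4, 5, 6) joins at step 8.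

**Three steps most likely to fail, with fallbacks**

Step 8 (most at risk). Hydride may add to quinone methide 18 and give the C-methyl compound instead of the trimer, and the alkaline medium may scramble the methylene bridges of 16 or 19 by retro-Michael cleavage (rottlerone-type change). The fallback sets out from 12 and comes back at 19. Reductive amination of 12 with dimethylamine and NaBH(OAc)3 in DCE/AcOH gives the Mannich base 1-[3-[(dimethylamino)methyl]-2,4-dihydroxy-6-methoxy-5-methylphenyl]butan-1-one F4, isolated as its stable ammonium salt. Heating F4 with 16 in dioxane at 90 °C, with neither hydride nor hydroxide present, expels dimethylamine to give the same quinone methide 18, which 16 traps to give 19.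

Step 7. The failure modes are the same over-reduction of 15 and double alkylation of 13. The fallback sets out from 5 and comes back at 16, and makes step 3 unnecessary. A Mannich reaction of aspidinol 5 with N,N-dimethylmethyleneiminium iodide in CH2Cl2 at rt puts the aminomethyl group on the only free ring carbon and gives 1-[3-[(dimethylamino)methyl]-2,6-dihydroxy-4-methoxy-5-methylphenyl]butan-1-one F3. Heating F3 with 13 (3 equiv) in dioxane at 90 °C releases 15 by retro-Mannich fragmentation and gives 16.

Step 6. The formyl group deactivates the ring, so C-acylation may stop at the aryl ester, or the Lewis acid may cleave the methoxy group next to the new ketone. The fallback sets out from 11 and comes back at 12. Both phenols are first acylated (butanoic anhydride, pyridine, DMAP) to give 2-formyl-5-methoxy-4-methyl-1,3-phenylene dibutanoate F1. A Fries rearrangement (TiCl4, MeNO2, 40 °C, or photo-Fries at 254 nm without Lewis acid) then moves one butanoyl group to the single free ring carbon and gives 4-butanoyl-2-formyl-3-hydroxy-5-methoxy-6-methylphenyl butanoate F2. Hydrolysis of the remaining ester with aqueous LiOH followed by acidification returns 12.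

**Further compounds**
F1 | step 6 | 2-formyl-5-methoxy-4-methyl-1,3-phenylene dibutanoate | CCCC(=O)Oc1cc(OC)c(C)c(OC(=O)CCC)c1C=O
F2 | step 6 | 4-butanoyl-2-formyl-3-hydroxy-5-methoxy-6-methylphenyl butanoate | CCCC(=O)Oc1c(C)c(OC)c(C(=O)CCC)c(O)c1C=O
F3 | step 7 | 1-[3-[(dimethylamino)methyl]-2,6-dihydroxy-4-methoxy-5-methylphenyl]butan-1-one | CCCC(=O)c1c(O)c(CN(C)C)c(OC)c(C)c1O
F4 | step 8 | 1-[3-[(dimethylamino)methyl]-2,4-dihydroxy-6-methoxy-5-methylphenyl]butan-1-one | CCCC(=O)c1c(OC)c(C)c(O)c(CN(C)C)c1O
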